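The data were computed with made-up constants; noise was put on by code.

| setting | dusk | spring | winter | flask |
|---|---|---|---|---|
| starting material | 0.10 M | 0.10 M | 0.20 M | 0.10 M |
| partner | 0.10 M | 0.22 M | 0.15 M | 0.150 M |
| second substrate | 0.20 M | 0.20 M | 0.20 M | 0.200 M |
| remark | run made earlier | run made earlier | run made earlier |  |
| time |  |  |  | 10 min |

| run | time / min | idle adduct / % | target / % |
|---|---|---|---|
| dusk | 0.667 | 10.3 | 14.1 |
| dusk | 1.33 | 11.9 | 15.9 |
| dusk | 2.50 | 10.3 | 14.2 |
| dusk | 4.00 | 8.8 | 11.0 |
| dusk | 8.00 | 4.8 | 5.7 |
| spring | 0.667 | 16.3 | 25.5 |
| spring | 2.00 | 16.3 | 25.9 |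
| spring | 4.00 | 13.7 | 19.7 |
| spring | 6.00 | 10.8 | 15.0 |
| spring | 8.00 | 8.0 | 10.4 |
| winter | 0.667 | 19.1 | 18.0 |
| winter | 2.00 | 20.7 | 20.6 |
| winter | 4.00 | 17.6 | 16.4 |
| winter | 6.00 | 14.7 | 13.1 |
| winter | 8.00 | 11.5 | 10.2 |

(each reading ± 0.3 percentage points)

- a species is counted by the starting material in it: one idle adduct counts as two
- amounts and yields of target count idle adduct too
- in an amount of target, one idle adduct counts as one target

- amount of idle adduct in percent of the starting material charged, at 1.0 min, 3.0 min, 6.0 min and 10 min

1. None of the earlier runs has the charge of this flask and none was read past 8.00 min, so we cannot read the flask off a run and must bracket it. It shares starting material and second substrate with dusk and spring, and its partner charge of 0.150 M lies above dusk's and below spring's. Spring reads more idle adduct than dusk at 8.00 min, so we take dusk as floor and spring as ceiling, and we place the flask a fraction 0.417 of the way up, reckoned on the partner charge.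

2. For the late end we define the drain constant, a pseudo-first-order constant read from the logarithm of the fall in idle adduct between the readings at 4.00 min and 8.00 min, per minute. Dusk reads 0.152 /min and spring 0.134 /min, so for the flask we take 0.144 /min.

3. Run on with their own constants, dusk and spring give 3.55% and 6.11% at 10 min. We tighten this from a flask value of 6.13% at 8.00 min, which gives 4.59% at 10 min, and, run backwards, 8.19% at 6.0 min and 12.6% at 3.0 min.

4. Near the peak, where dusk still rises from 10.3% to 11.9%, the backward line serves us as a ceiling of 16.9% at 1.0 min. The floor is the weighted reading at 0.667 min, 12.8%, and we commit to the midpoint, 14.8%.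

5. The forecast, which calls the adduct “a fast reservoir of target that drains”, gives 13.6%, 11.9%, 8.3% and 4.5%. Its first and last values stand inside our brackets, and it parts from our line most at 1.0 min.

The flask gives 14.7%, 12.7%, 8.59% and 4.70%, inside both brackets, and the forecast held.

    starting material + partner ⇌ target (K = 3.20 /M, k = 0.0650 /M/s)
    second substrate + partner ⇌ second product (K = 0.200 /M, k = 0.00200 /M/s)
    target ⇌ isomer of the product (K = 0.420, k = 0.00600 /s)
    partner → decomposed reagent (k = 0.00620 /s)
    starting material + target ⇌ idle adduct, settled at all times (K = 7.80 /M)

After its peak the idle adduct falls because partner goes to decomposed reagent while target returns to starting material and partner: at 10 min the flask holds 4.70%, against 16.9% without the decomposition and 18.0% without the return. The flask's own drain from 6.0 min to 10 min is 0.151 /min, beside our 0.144 /min. Carried to winter, with the flask's partner charge and twice its starting material, 0.144 /min takes 17.6% at 4.00 min to 9.89% at 8.00 min, where winter reads 11.5%.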